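**Plan**
- Retrosynthesis cuts, in order: the acetate C–O bond (acetate opening of an oxirane); the glyceryl ester C–O bond (esterification with (S)-glycidol); C9–C11 (sp2–sp3 cross-coupling of a C9 enol triflate); C3–C4 of ring A (radical closure); C10–C1 and C10–CH3 (two enolate alkylations). This leaves (S)-carvone as ring B (labdane numbering throughout).
- Enabling feature: ring A has the gem-dimethyl carbon C4 next to ring-fusion C5 and a C1–C2–C3 chain on quaternary C10. An isopropenyl group on C5 and a 2-(methoxycarbonyl)allyl arm on C10 of a carvone ring B, which already holds the C8 methyl and the C9 oxygen, are therefore one C3–C4 bond away from the decalin.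
- Forward: ring B is bought; C10 is made quaternary; ring A closes by hydrogen-atom-transfer radical cyclization; the helper ester at C2 is removed; the enone becomes the C9 enol triflate; the side chain is joined by B-alkyl Suzuki coupling; the glyceryl acetate end is added last.
- Stereochemistry: C5 comes from (S)-carvone; C10 from alkylation anti to the isopropenyl group, which fixes the trans ring fusion; C13 from an iridium-catalysed asymmetric allylic alkylation; glycerol C2 from (S)-glycidol, untouched because acetate attacks the terminal oxirane carbon.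

Key step: step 3

Assumption: the (Sa,S,S) antipode of the phosphoramidite ligand in step 8 is taken to give the (R)-configured branched malonate 16. If the optical rotation of 17 shows the opposite sense, the (Ra,R,R) ligand is used and nothing else changes.

**Route**

Step 1
Reactants: 1 (S)-carvone
Product: 3 (5S,6R)-6-methylcarvone (trans isomer; the minor cis epimer is carried along), via lithium enolate of carvone 2 (not isolated)
Conditions: LiN(i-Pr)2 (LDA, 1.1 equiv), THF, −78 °C; then MeI, −78 → 0 °C
Reagents that add atoms: iodomethane, CI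
Why: Kinetic deprotonation at the α′ methylene (the future C10) gives the cross-conjugated enolate, and its SN2 methylation is a standard enolate alkylation; the new centre forms mainly trans to the isopropenyl group but is made planar again in step 2, so its configuration does not matter.

Step 2
Reactants: 3 (5S,6R)-6-methylcarvone; 4 methyl 2-(bromomethyl)acrylate
Product: 6 methyl 2-{[(1R,6R)-1,3-dimethyl-2-oxo-6-(prop-1-en-2-yl)cyclohex-3-en-1-yl]methyl}prop-2-enoate, via lithium enolate of methylcarvone 5 (not isolated)
Conditions: LiN(i-Pr)2 (LDA, 1.2 equiv), THF, −78 → 0 °C; then 4, DMPU, −78 → −20 °C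
Reagents that add atoms: none
Why: Enolate alkylation of the tetrasubstituted lithium enolate with the activated allylic bromide should occur on the face opposite the neighbouring isopropenyl group, which sets quaternary C10 with the acrylate arm trans and the methyl cis to the isopropenyl group.

Step 3
Reactants: 6 methyl 2-{[(1R,6R)-1,3-dimethyl-2-oxo-6-(prop-1-en-2-yl)cyclohex-3-en-1-yl]methyl}prop-2-enoate
Product: 7 methyl (4aR,8aR)-4,4,7,8a-tetramethyl-8-oxo-1,2,3,4,4a,5,8,8a-octahydronaphthalene-2-carboxylate (mixture of C2 epimers)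
Conditions: Fe(acac)3 (0.3 equiv), PhSiH3 (2.5 equiv), EtOH/ethylene glycol (5:1), 0.02 M, 60 °C
Reagents that add atoms: none
Why: An iron hydride formed from Fe(acac)3 and PhSiH3 transfers a hydrogen atom to the CH2 terminus of the isopropenyl group (Markovnikov), the tertiary C4 radical adds to the terminal carbon C3 of the tethered acrylate, and the α-ester radical at C2 is reduced by divalent iron to the enolate and protonated by ethanol. The closest known reaction type is the iron-hydride hydrogen-atom-transfer reductive olefin coupling (a radical conjugate addition of Giese type) in its intramolecular form, which is established for ring closures of this kind. Ring A closes in the 6-endo-trig mode through the new C3–C4 bond. The only new stereocentre is C2, which is left uncontrolled because it becomes a CH2 group in step 5; the trans ring fusion is not made here but follows from C5 of carvone and the anti alkylation at C10, which hold the two reacting arms trans on ring B. The step needs hydrogen-atom transfer at the isopropenyl group in preference to the enone and acrylate alkenes, and 6-endo in preference to 5-exo closure. The first should be secured because the electron-rich 1,1-disubstituted alkene is the preferred hydrogen-atom acceptor while electron-poor alkenes act as radical traps, and the second by the polarity match of the nucleophilic tertiary radical with the unsubstituted β-carbon of the acrylate, whereas 5-exo attack would have to strike the substituted α-carbon.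

Step 4
Reactants: 7 methyl (4aR,8aR)-4,4,7,8a-tetramethyl-8-oxo-1,2,3,4,4a,5,8,8a-octahydronaphthalene-2-carboxylate
Product: 8 (4aR,8aR)-4,4,7,8a-tetramethyl-8-oxo-1,2,3,4,4a,5,8,8a-octahydronaphthalene-2-carboxylic acid (C2 epimers)
Conditions: LiOH·H2O (3 equiv), THF/MeOH/H2O (3:1:1), rt; then 1 M HCl
Reagents that add atoms: lithium hydroxide, [Li+].[OH-]
Why: Saponification of an unhindered secondary methyl ester (ester hydrolysis); epimerisation at C2 is irrelevant and the α-methyl enone should tolerate hydroxide at room temperature.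

Step 5
Reactants: 8 (4aR,8aR)-4,4,7,8a-tetramethyl-8-oxo-1,2,3,4,4a,5,8,8a-octahydronaphthalene-2-carboxylic acid
Product: 10 (4aR,8aR)-2,5,5,8a-tetramethyl-4a,5,6,7,8,8a-hexahydronaphthalen-1(4H)-one, via thiohydroxamate ester 9 (not isolated)
Conditions: N-hydroxypyridine-2-thione, DCC, DMAP (cat.), CH2Cl2, 0 °C → rt, dark; then t-BuSH (excess), hν (tungsten lamp), rt
Reagents that add atoms: none
Why: Barton reductive decarboxylation: the thiohydroxamate ester fragments under visible light to the secondary C2 radical, which the thiol should reduce faster than it can reach the enone, so the C2 stereocentre is erased.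

Step 6
Reactants: 10 (4aR,8aR)-2,5,5,8a-tetramethyl-4a,5,6,7,8,8a-hexahydronaphthalen-1(4H)-one
Product: 12 (4aR,8aR)-2,5,5,8a-tetramethyl-3,4,4a,5,6,7,8,8a-octahydronaphthalen-1-yl trifluoromethanesulfonate, via lithium enolate of the decalone 11 (not isolated)
Conditions: LiBH(s-Bu)3 (L-Selectride, 1.1 equiv), THF, −78 °C; then PhNTf2, −78 °C → rt; aq. NH4Cl
Reagents that add atoms: N-phenylbis(trifluoromethanesulfonimide), O=S(=O)(N(c1ccccc1)S(=O)(=O)C(F)(F)F)C(F)(F)F
Why: Conjugate reduction of the hindered cyclohexenone by the bulky borohydride gives the C8–C9 enolate (the only one possible, since C10 is quaternary), and O-sulfonylation with the triflimide gives the tetrasubstituted enol triflate (reductive enolate triflation).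

Step 7
Reactants: 13 (E)-but-2-en-1-ol
Product: 14 (E)-but-2-en-1-yl methyl carbonate
Conditions: ClCO2Me, pyridine, CH2Cl2, 0 °C → rt
Reagents that add atoms: methyl chloroformate, COC(=O)Cl
Why: Acylation of a primary allylic alcohol with a chloroformate (carbonate formation) leaves the E alkene untouched.

Step 8
Reactants: 14 (E)-but-2-en-1-yl methyl carbonate; 15 dimethyl malonate
Product: 16 dimethyl 2-[(2R)-but-3-en-2-yl]propanedioate
Conditions: 15 (1.5 equiv), [Ir(cod)Cl]2 (2 mol%), (Sa,S,S)-O,O′-(1,1′-binaphthyl-2,2′-diyl) N,N-bis(1-phenylethyl)phosphoramidite (4 mol%), 1,5,7-triazabicyclo[4.4.0]dec-5-ene (8 mol%), THF, rt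
Reagents that add atoms: none
Why: Iridium–phosphoramidite-catalysed asymmetric allylic alkylation: the malonate, deprotonated by the methoxide released from the carbonate, attacks the substituted terminus of the allyliridium complex to give the branched product, and the chiral ligand sets the methyl-bearing stereocentre (the future C13).

Step 9
Reactants: 16 dimethyl 2-[(2R)-but-3-en-2-yl]propanedioate
Product: 17 methyl (3S)-3-methylpent-4-enoate
Conditions: NaCl, DMSO/H2O, 150 °C; product distilled
Reagents that add atoms: none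
Why: Krapcho dealkoxycarbonylation removes one ester group; the stereocentre is β to the carbonyl and is not touched (its descriptor changes from R to S only through the priority rules).

Step 10
Reactants: 12 (4aR,8aR)-2,5,5,8a-tetramethyl-3,4,4a,5,6,7,8,8a-octahydronaphthalen-1-yl trifluoromethanesulfonate; 17 methyl (3S)-3-methylpent-4-enoate
Product: 19 methyl (3R)-3-methyl-5-[(4aR,8aR)-2,5,5,8a-tetramethyl-3,4,4a,5,6,7,8,8a-octahydronaphthalen-1-yl]pentanoate, via alkyl-9-BBN borane 18 (not isolated)
Conditions: 17, 9-BBN-H, THF, 0 °C → rt; then 12, Pd(dppf)Cl2 (10 mol%), AsPh3 (10 mol%), K3PO4 (3 M aq.), DMF, 60 °C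
Reagents that add atoms: none
Why: Anti-Markovnikov hydroboration of the terminal alkene followed by B-alkyl Suzuki–Miyaura coupling of the primary alkylborane with the enol triflate forms the C9–C11 bond and keeps the alkene at C8–C9; no stereocentre is formed.

Step 11
Reactants: 19 methyl (3R)-3-methyl-5-[(4aR,8aR)-2,5,5,8a-tetramethyl-3,4,4a,5,6,7,8,8a-octahydronaphthalen-1-yl]pentanoate
Product: 20 (3R)-3-methyl-5-[(4aR,8aR)-2,5,5,8a-tetramethyl-3,4,4a,5,6,7,8,8a-octahydronaphthalen-1-yl]pentanoic acid
Conditions: LiOH·H2O (5 equiv), THF/MeOH/H2O (3:1:1), 50 °C; then 1 M HCl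
Reagents that add atoms: lithium hydroxide, [Li+].[OH-]
Why: Saponification of a primary-chain methyl ester (ester hydrolysis); C13 is β to the carboxyl group and cannot epimerise.

Step 12
Reactants: 20 (3R)-3-methyl-5-[(4aR,8aR)-2,5,5,8a-tetramethyl-3,4,4a,5,6,7,8,8a-octahydronaphthalen-1-yl]pentanoic acid; 21 (S)-glycidol
Product: 22 [(2R)-oxiran-2-yl]methyl (3R)-3-methyl-5-[(4aR,8aR)-2,5,5,8a-tetramethyl-3,4,4a,5,6,7,8,8a-octahydronaphthalen-1-yl]pentanoate
Conditions: 21 (1.5 equiv), DCC, DMAP (cat.), CH2Cl2, 0 °C → rt
Reagents that add atoms: none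
Why: Steglich esterification acylates the primary hydroxyl of glycidol under neutral conditions without opening the oxirane, so the glycerol stereocentre is carried over unchanged (the descriptor changes from S to R only through the priority rules).

Step 13
Reactants: 22 [(2R)-oxiran-2-yl]methyl (3R)-3-methyl-5-[(4aR,8aR)-2,5,5,8a-tetramethyl-3,4,4a,5,6,7,8,8a-octahydronaphthalen-1-yl]pentanoate
Product: 23 (2R)-3-(acetyloxy)-2-hydroxypropyl (3R)-3-methyl-5-[(4aR,8aR)-2,5,5,8a-tetramethyl-3,4,4a,5,6,7,8,8a-octahydronaphthalen-1-yl]pentanoate (CNP0137802.3)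
Conditions: AcOH (10 equiv), n-Bu4NOAc (0.1 equiv), toluene, 60 °C
Reagents that add atoms: acetic acid, CC(=O)O
Why: Carboxylate opening of a terminal epoxide: acetate, with acetic acid as proton source, should attack the unsubstituted oxirane carbon in SN2 fashion, so the secondary carbinol centre keeps its configuration and the 1,3-diacylglycerol forms directly.

**Compound list**

1 | (S)-carvone, (5S)-2-methyl-5-(prop-1-en-2-yl)cyclohex-2-en-1-one | CC1=CC[C@@H](CC1=O)C(C)=C | starting material
2 | lithium enolate of carvone (C1–C6 cross-conjugated dienolate) | CC1=CC[C@@H](C=C1O[Li])C(C)=C | intermediate (not isolated)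
3 | (5S,6R)-2,6-dimethyl-5-(prop-1-en-2-yl)cyclohex-2-en-1-one (trans-6-methylcarvone; minor cis epimer carried along) | C[C@H]1C(=O)C(C)=CC[C@@H]1C(C)=C | intermediate
4 | methyl 2-(bromomethyl)acrylate | COC(=O)C(=C)CBr | starting material
5 | lithium enolate of 6-methylcarvone | CC1=CC[C@@H](C(C)=C1O[Li])C(C)=C | intermediate (not isolated)
6 | methyl 2-{[(1R,6R)-1,3-dimethyl-2-oxo-6-(prop-1-en-2-yl)cyclohex-3-en-1-yl]methyl}prop-2-enoate (acrylate arm trans to isopropenyl) | COC(=O)C(=C)C[C@@]1(C)C(=O)C(C)=CC[C@@H]1C(C)=C | intermediate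
7 | methyl (4aR,8aR)-4,4,7,8a-tetramethyl-8-oxo-1,2,3,4,4a,5,8,8a-octahydronaphthalene-2-carboxylate (trans-decalin enone, C2 epimers) | O=C1C(C)=CC[C@@H]2C(C)(C)CC(C(=O)OC)C[C@@]12C | intermediate
8 | (4aR,8aR)-4,4,7,8a-tetramethyl-8-oxo-1,2,3,4,4a,5,8,8a-octahydronaphthalene-2-carboxylic acid (C2 epimers) | O=C1C(C)=CC[C@@H]2C(C)(C)CC(C(=O)O)C[C@@]12C | intermediate
9 | 2-thioxopyridin-1(2H)-yl ester of acid 8 (thiohydroxamate ester) | O=C1C(C)=CC[C@@H]2C(C)(C)CC(C(=O)On3ccccc3=S)C[C@@]12C | intermediate (not isolated)
10 | (4aR,8aR)-2,5,5,8a-tetramethyl-4a,5,6,7,8,8a-hexahydronaphthalen-1(4H)-one | O=C1C(C)=CC[C@@H]2C(C)(C)CCC[C@@]12C | intermediate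
11 | lithium (4aR,8aR)-2,5,5,8a-tetramethyl-3,4,4a,5,6,7,8,8a-octahydronaphthalen-1-olate | [Li]OC1=C(C)CC[C@@H]2C(C)(C)CCC[C@@]12C | intermediate (not isolated)
12 | (4aR,8aR)-2,5,5,8a-tetramethyl-3,4,4a,5,6,7,8,8a-octahydronaphthalen-1-yl trifluoromethanesulfonate | O=S(=O)(OC1=C(C)CC[C@@H]2C(C)(C)CCC[C@@]12C)C(F)(F)F | intermediate
13 | (E)-but-2-en-1-ol (trans-crotyl alcohol) | C/C=C/CO | starting material
14 | (E)-but-2-en-1-yl methyl carbonate | C/C=C/COC(=O)OC | intermediate
15 | dimethyl malonate | COC(=O)CC(=O)OC | starting material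
16 | dimethyl 2-[(2R)-but-3-en-2-yl]propanedioate | COC(=O)C(C(=O)OC)[C@H](C)C=C | intermediate
17 | methyl (3S)-3-methylpent-4-enoate | COC(=O)C[C@H](C)C=C | intermediate
18 | methyl (3R)-5-(9-borabicyclo[3.3.1]nonan-9-yl)-3-methylpentanoate | COC(=O)C[C@H](C)CCB1C2CCCC1CCC2 | intermediate (not isolated)
19 | methyl (3R)-3-methyl-5-[(4aR,8aR)-2,5,5,8a-tetramethyl-3,4,4a,5,6,7,8,8a-octahydronaphthalen-1-yl]pentanoate | COC(=O)C[C@H](C)CCC1=C(C)CC[C@@H]2C(C)(C)CCC[C@@]12C | intermediate
20 | (3R)-3-methyl-5-[(4aR,8aR)-2,5,5,8a-tetramethyl-3,4,4a,5,6,7,8,8a-octahydronaphthalen-1-yl]pentanoic acid (5R,10R,13R in labdane numbering) | OC(=O)C[C@H](C)CCC1=C(C)CC[C@@H]2C(C)(C)CCC[C@@]12C | intermediate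
21 | (S)-glycidol, [(2S)-oxiran-2-yl]methanol | OC[C@H]1CO1 | starting material
22 | [(2R)-oxiran-2-yl]methyl (3R)-3-methyl-5-[(4aR,8aR)-2,5,5,8a-tetramethyl-3,4,4a,5,6,7,8,8a-octahydronaphthalen-1-yl]pentanoate | O=C(OC[C@H]3CO3)C[C@H](C)CCC1=C(C)CC[C@@H]2C(C)(C)CCC[C@@]12C | intermediate
23 | (2R)-3-(acetyloxy)-2-hydroxypropyl (3R)-3-methyl-5-[(4aR,8aR)-2,5,5,8a-tetramethyl-3,4,4a,5,6,7,8,8a-octahydronaphthalen-1-yl]pentanoate | CC(=O)OC[C@@H](O)COC(=O)C[C@H](C)CCC1=C(C)CC[C@@H]2C(C)(C)CCC[C@@]12C | target

**Count**

Total: 13 steps. Longest linear sequence: 10 steps (steps 1–6 and 10–13 from (S)-carvone); the side-chain branch (steps 7–9) joins at step 10.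

**Steps most likely to fail**

Step 10. Transmetalation and reductive elimination at the crowded tetrasubstituted alkenylpalladium centre, flanked by quaternary C10 and the C8 methyl, may be slower than β-hydride elimination or protodeboronation of the alkylborane and hydrolysis of the triflate. The fallback replaces the sp3 partner by an sp2 partner, which tolerates hindrance better, and sets out from 17 and 12. Cross-metathesis of 17 with vinylboronic acid pinacol ester (second-generation Grubbs catalyst, RuCl2(=CHPh)(PCy3)(H2IMes), CH2Cl2, 40 °C) should give methyl (3S,4E)-3-methyl-5-(4,4,5,5-tetramethyl-1,3,2-dioxaborolan-2-yl)pent-4-enoate F1. Alkenyl–alkenyl Suzuki coupling of F1 with 12 (Pd(PPh3)4, K3PO4 aq., dioxane, 80 °C) should then give the diene ester methyl (3S,4E)-3-methyl-5-[(4aR,8aR)-2,5,5,8a-tetramethyl-3,4,4a,5,6,7,8,8a-octahydronaphthalen-1-yl]pent-4-enoate F2. Diimide reduction (2-nitrobenzenesulfonyl hydrazide, Et3N, CH2Cl2, rt) should saturate only the disubstituted side-chain alkene and leave the tetrasubstituted ring alkene, which brings the route back at 19.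

Step 3. Hydrogen-atom transfer may not discriminate well enough between the isopropenyl group and the acrylate or enone, or the tertiary radical may be reduced before it closes the ring. The fallback generates the same C4 radical by halogen-atom abstraction and sets out from 6. Markovnikov hydrobromination of the isopropenyl group (HBr in AcOH, 1 equiv, 0 °C; the electron-poor alkenes should not be protonated) should give the tertiary bromide methyl 2-{[(1R,6S)-6-(2-bromopropan-2-yl)-1,3-dimethyl-2-oxocyclohex-3-en-1-yl]methyl}prop-2-enoate F3. Slow addition of Bu3SnH with AIBN in benzene at 80 °C should then close ring A through the same 6-endo addition, C3–C4 bond and trans fusion, and the route is rejoined at 7.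

Step 13. Acetate attack may lose regiocontrol, or the 2-hydroxyl of the product may take over a neighbouring acyl group under the warm carboxylate conditions. The fallback builds the glyceryl end from a protected diol and sets out from 20. Steglich esterification of 20 with (S)-solketal (CC1(C)OC[C@@H](O1)CO; DCC, DMAP, CH2Cl2) should give the solketal ester [(4R)-2,2-dimethyl-1,3-dioxolan-4-yl]methyl (3R)-3-methyl-5-[(4aR,8aR)-2,5,5,8a-tetramethyl-3,4,4a,5,6,7,8,8a-octahydronaphthalen-1-yl]pentanoate F4. Acetonide removal (Dowex 50W in its H+ form, MeOH/H2O, rt) should give the 1-monoacylglycerol (2R)-2,3-dihydroxypropyl (3R)-3-methyl-5-[(4aR,8aR)-2,5,5,8a-tetramethyl-3,4,4a,5,6,7,8,8a-octahydronaphthalen-1-yl]pentanoate F5. This diol can itself undergo acyl migration, so it is kept cold and acetylated at once on the primary hydroxyl (AcCl, 2,4,6-collidine, CH2Cl2, −78 °C), which returns the route at 23.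

**Further compounds**

F1 | step 10 | methyl (3S,4E)-3-methyl-5-(4,4,5,5-tetramethyl-1,3,2-dioxaborolan-2-yl)pent-4-enoate | COC(=O)C[C@H](C)/C=C/B1OC(C)(C)C(C)(C)O1
F2 | step 10 | methyl (3S,4E)-3-methyl-5-[(4aR,8aR)-2,5,5,8a-tetramethyl-3,4,4a,5,6,7,8,8a-octahydronaphthalen-1-yl]pent-4-enoate | COC(=O)C[C@H](C)/C=C/C1=C(C)CC[C@@H]2C(C)(C)CCC[C@@]12C
F3 | step 3 | methyl 2-{[(1R,6S)-6-(2-bromopropan-2-yl)-1,3-dimethyl-2-oxocyclohex-3-en-1-yl]methyl}prop-2-enoate | COC(=O)C(=C)C[C@@]1(C)C(=O)C(C)=CC[C@@H]1C(C)(C)Br
F4 | step 13 | [(4R)-2,2-dimethyl-1,3-dioxolan-4-yl]methyl (3R)-3-methyl-5-[(4aR,8aR)-2,5,5,8a-tetramethyl-3,4,4a,5,6,7,8,8a-octahydronaphthalen-1-yl]pentanoate | CC3(C)OC[C@@H](O3)COC(=O)C[C@H](C)CCC1=C(C)CC[C@@H]2C(C)(C)CCC[C@@]12C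
F5 | step 13 | (2R)-2,3-dihydroxypropyl (3R)-3-methyl-5-[(4aR,8aR)-2,5,5,8a-tetramethyl-3,4,4a,5,6,7,8,8a-octahydronaphthalen-1-yl]pentanoate | OC[C@@H](O)COC(=O)C[C@H](C)CCC1=C(C)CC[C@@H]2C(C)(C)CCC[C@@]12C
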